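Assumption: the target is handled as the enol tautomer written in its SMILES (4-OH hydrogen-bonded to the 5-acyl group, 6-ketone), and tautomers are not counted as separate compounds.

**Retrosynthetic overview**
1. 11 ⇒ 9 + prenyl acetate 10: the C3a–prenyl bond is made last by alkylative dearomatisation, with the C2 stereocentre of the existing dihydrofuran directing the prenyl group trans.
2. 9 ⇒ 6: one-pot asymmetric epoxidation of both prenyl groups, then opening of one oxirane by the 4-phenoxide.
3. 6 ⇒ 3 + 2 × 4 (double C-prenylation); 3 ⇒ 1 + 2 (Friedel–Crafts acylation).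
4. Ring order: the benzene ring is bought (1); two oxiranes and then the dihydrofuran form together in step 3; the carbocycle is dearomatised to the cyclohexadienone in step 4.

**Route**

Step 1
Reactants: 1 phloroglucinol (benzene-1,3,5-triol); 2 isobutyryl chloride (2-methylpropanoyl chloride)
Product: 3 phlorisobutyrophenone [2-methyl-1-(2,4,6-trihydroxyphenyl)propan-1-one]
Conditions: AlCl3 (4 equiv), PhNO2, 80 °C; then aq. HCl
Reagents that add atoms: isobutyryl chloride 2, CC(C)C(Cl)=O
Why: Friedel–Crafts C-acylation of the very electron-rich symmetric triol stops at the mono-ketone because the first acyl group deactivates the ring, and no stereocentre is formed.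

Step 2
Reactants: 3 phlorisobutyrophenone; 4 prenyl bromide (1-bromo-3-methylbut-2-ene, 2.1 equiv)
Product: 6 deoxycohumulone [2-methyl-1-{2,4,6-trihydroxy-3,5-bis(3-methylbut-2-en-1-yl)phenyl}propan-1-one], via 3-prenylphlorisobutyrophenone 5 (not isolated)
Conditions: KOH (10% aq.), 0 °C, 2 h
Reagents that add atoms: prenyl bromide 4, CC(C)=CCBr
Why: In water the phenoxide oxygen is hydrogen-bonded, so the soft allylic bromide alkylates the two free ring carbons in turn (phenoxide C-alkylation), giving the symmetric 3,5-diprenyl compound without any stereocentre.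

Step 3
Reactants: 6 deoxycohumulone
Product: 9 1-[(2S)-7-{[(2R)-3,3-dimethyloxiran-2-yl]methyl}-4,6-dihydroxy-2-(2-hydroxypropan-2-yl)-2,3-dihydro-1-benzofuran-5-yl]-2-methylpropan-1-one, via monoepoxide 7 (not isolated), via bisepoxide 8 (not isolated)
Conditions: 1,2:4,5-di-O-isopropylidene-β-D-erythro-2,3-hexodiulo-2,6-pyranose (Shi ketone, 1.0 equiv), KHSO5 (Oxone, 3 equiv), K2CO3 (pH held at 8–8.5), Bu4NHSO4, MeCN–CH2(OMe)2–aq. Na2B4O7/Na2EDTA, −5 °C, 3 h; then 20 °C, pH 8.5, until 8 is consumed
Reagents that add atoms: potassium peroxymonosulfate KHSO5 (Oxone), [K+].[O-]S(=O)(=O)OO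
Why: Shi asymmetric epoxidation by the chiral dioxirane oxidises the two trisubstituted alkenes faster than the acyl-deactivated, mostly un-ionised arene and sets both oxirane CH centres as R under reagent control (the minor enantiomer is carried off as the meso R,S bisepoxide), after which the most acidic, unchelated 4-phenoxide opens one of the two homotopic oxiranes of 8 by 5-exo-tet SN2 attack at CH with inversion, giving the 2S dihydrofuran and leaving the second R oxirane beside a less acidic chelated OH.

Step 4
Reactants: 9 the (2S)-dihydrobenzofuran (R)-epoxide from step 3; 10 prenyl acetate (3-methylbut-2-en-1-yl acetate, 1.05 equiv)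
Product: 11 CNP0395488.1 [(2S,3aR)-7-{[(2R)-3,3-dimethyloxiran-2-yl]methyl}-4-hydroxy-2-(2-hydroxypropan-2-yl)-3a-(3-methylbut-2-en-1-yl)-5-(2-methylpropanoyl)-3,3a-dihydro-1-benzofuran-6(2H)-one]
Conditions: Pd(PPh3)4 (5 mol %), Et3N (2.5 equiv), THF, 0 → 23 °C
Reagents that add atoms: prenyl acetate 10, CC(C)=CCOC(C)=O
Why: Tsuji–Trost alkylative dearomatisation in which the phenoxide carbon attacks the unsubstituted terminus of the π-prenyl palladium cation (O-prenyl ethers re-ionise and funnel to carbon), C3a being expected to be favoured over the pseudo-symmetric C7 because its three substituents are tied back in rings and its pyramidalisation relieves the strain of the fused five-membered ring, and the new bond forming on the face anti to the bulky 2-(2-hydroxypropan-2-yl) group as in the trans-selective alkylation of γ-substituted butyrolactone enolates, which sets 3aR while the weak amine base keeps phenoxide O6 from opening the neighbouring oxirane.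

**Compound list**
1 | phloroglucinol (benzene-1,3,5-triol) | Oc1cc(O)cc(O)c1 | starting material
2 | isobutyryl chloride | CC(C)C(Cl)=O | starting material
3 | phlorisobutyrophenone | CC(C)C(=O)c1c(O)cc(O)cc1O | intermediate
4 | prenyl bromide | CC(C)=CCBr | starting material
5 | 3-prenylphlorisobutyrophenone (formed in the flask in step 2) | CC(C)C(=O)c1c(O)cc(O)c(CC=C(C)C)c1O | intermediate
6 | deoxycohumulone | CC(C)C(=O)c1c(O)c(CC=C(C)C)c(O)c(CC=C(C)C)c1O | intermediate
7 | monoepoxide, 1-[3-{[(2R)-3,3-dimethyloxiran-2-yl]methyl}-2,4,6-trihydroxy-5-(3-methylbut-2-en-1-yl)phenyl]-2-methylpropan-1-one (formed in the flask in step 3) | CC(C)C(=O)c1c(O)c(CC=C(C)C)c(O)c(C[C@H]2OC2(C)C)c1O | intermediate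
8 | bisepoxide, 1-[3,5-bis{[(2R)-3,3-dimethyloxiran-2-yl]methyl}-2,4,6-trihydroxyphenyl]-2-methylpropan-1-one (formed in the flask in step 3) | CC(C)C(=O)c1c(O)c(C[C@H]2OC2(C)C)c(O)c(C[C@H]2OC2(C)C)c1O | intermediate
9 | 1-[(2S)-7-{[(2R)-3,3-dimethyloxiran-2-yl]methyl}-4,6-dihydroxy-2-(2-hydroxypropan-2-yl)-2,3-dihydro-1-benzofuran-5-yl]-2-methylpropan-1-one | CC(C)C(=O)c1c(O)c2C[C@@H](C(C)(C)O)Oc2c(C[C@H]3OC3(C)C)c1O | intermediate
10 | prenyl acetate | CC(C)=CCOC(C)=O | starting material
11 | CNP0395488.1, (2S,3aR)-configured, (2R)-oxirane | CC(C)=CC[C@]12C[C@@H](C(C)(C)O)OC1=C(C[C@H]1OC1(C)C)C(=O)C(C(=O)C(C)C)=C2O | target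

**Totals and risks**
Total steps: 4. Longest linear sequence: 4 (1 → 3 → 6 → 9 → 11).

Step 4 is the most likely to fail. C7 is related to C3a by the pseudo-symmetry of 9 and can be prenylated instead, so the site selectivity is the main uncertainty of the route; the C7 isomer is a constitutional isomer and separable. The phenoxide of 9 can also attack the oxirane at C7. The fallback fixes the quaternary carbon before any oxirane exists. It sets out from 6. An enantioselective alkylative dearomatisation with allyl methyl carbonate, Pd2(dba)3 and the DACH-phenyl Trost ligand N,N'-(cyclohexane-1,2-diyl)bis[2-(diphenylphosphanyl)benzamide] (enantiomer chosen by screening) desymmetrises the two prenyl-bearing carbons. It gives (4S)-4-allyl-3,5-dihydroxy-2,4-diprenyl-6-isobutyrylcyclohexa-2,5-dien-1-one F1. The Shi protocol of step 3 then epoxidises the two trisubstituted alkenes and leaves the monosubstituted allyl group untouched. The resulting bis[(2R)-oxirane] F2 is not isolated: the enol oxygen beside the quaternary carbon opens the geminal oxirane (5-exo-tet, inversion) to the 3a-allyl analogue of the target F3. Any cis diastereomer arising from the minor enantiomer of F1 is removed by chromatography. Cross-metathesis of F3 with 2-methylbut-2-ene and second-generation Grubbs catalyst RuCl2(=CHPh)(PCy3)(H2IMes) converts allyl into prenyl and comes back to the route at 11.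

Step 3 is the next most likely to fail. The dioxirane may hydroxylate the electron-rich ring of the free triol, and the second oxirane may close onto O6 once 9 has formed. The fallback masks the phenol that triggers both problems. It sets out from 6. One equivalent of Ac2O with Et3N at −20 °C acetylates only the unchelated 4-OH and gives 4-O-acetyldeoxycohumulone F4. Its ring is neither ionised nor electron-rich, so Shi epoxidation under standard conditions gives the bisepoxide acetate F5. K2CO3 (0.2 equiv) in MeOH at 0 °C then removes the acetate, and the released 4-phenoxide closes the dihydrofuran, coming back to the route at 9.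

Step 2 is the third. Base-mediated prenylation gives statistical mixtures of mono-, di- and tri-prenylated and O-prenylated material. The fallback sets out from 3 and comes back at 6. It is a Friedel–Crafts prenylation with 2-methylbut-3-en-2-ol and BF3·OEt2 in dioxane at 20 °C, which goes through the dimethylallyl cation on the neutral phenol and cannot give dearomatised gem-dialkylated by-products. This detour makes no new compound F0.

Further compounds
F1 | step 4 | (4S)-3,5-dihydroxy-2,4-bis(3-methylbut-2-en-1-yl)-6-(2-methylpropanoyl)-4-(prop-2-en-1-yl)cyclohexa-2,5-dien-1-one | C=CC[C@]1(CC=C(C)C)C(O)=C(CC=C(C)C)C(=O)C(C(=O)C(C)C)=C1O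
F2 | step 4 | bis[(2R)-oxirane] of F1 (not isolated) | C=CC[C@]1(C[C@H]2OC2(C)C)C(O)=C(C[C@H]2OC2(C)C)C(=O)C(C(=O)C(C)C)=C1O
F3 | step 4 | 3a-allyl analogue of 11, (2S,3aR), (2R)-oxirane | C=CC[C@]12C[C@@H](C(C)(C)O)OC1=C(C[C@H]1OC1(C)C)C(=O)C(C(=O)C(C)C)=C2O
F4 | step 3 | 4-O-acetyldeoxycohumulone, 3,5-dihydroxy-2,6-bis(3-methylbut-2-en-1-yl)-4-(2-methylpropanoyl)phenyl acetate | CC(C)C(=O)c1c(O)c(CC=C(C)C)c(OC(C)=O)c(CC=C(C)C)c1O
F5 | step 3 | bisepoxide acetate, 2,6-bis{[(2R)-3,3-dimethyloxiran-2-yl]methyl}-3,5-dihydroxy-4-(2-methylpropanoyl)phenyl acetate | CC(C)C(=O)c1c(O)c(C[C@H]2OC2(C)C)c(OC(C)=O)c(C[C@H]2OC2(C)C)c1O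
F0 | step 2 | none | none
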